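## Retrosynthetic overview
- The last step is global O-demethylation of a heptamethyl ether. All four stereocentres and both trans-2,3-diaryl-dihydrobenzofuran rings come from one new step: a chiral-sulfide-catalysed double [4+1] annulation of a bis(o-hydroxybenzhydryl sulfone) with a 4-methoxybenzyl sulfonium ylide.
- The bis-sulfone comes from a bis-benzhydrol on the central resorcinol ring (ring B). Two aryl-metal additions build it: a Grignard addition at the aldehyde of ring B, then Li/Br exchange and addition to a stilbenyl salicylaldehyde.
- The E-stilbene is made first, by a Heck reaction on 5-bromosalicylaldehyde. Ring B comes from 2-bromo-4,6-dimethoxybenzaldehyde, with selective ortho-demethylation giving the phenol that later closes one dihydrobenzofuran.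

**Assumptions (one line):** The target is all-trans with CIP descriptors (2S,3S,2′S,3′S), read from the SMILES. Compound 4 and the (2S,5S)-sulfide 12 are treated as commercial. The (2S,5S)-sulfide is assumed to give the S,S sense of induction; its enantiomer is used if a model reaction shows the opposite.

## Route

**Step 1**
Reactants: 1 (5-bromo-2-hydroxybenzaldehyde); 2 (3,5-dimethoxystyrene)
Product: 3, 5-[(E)-2-(3,5-dimethoxyphenyl)ethenyl]-2-hydroxybenzaldehyde
Conditions: Pd(OAc)2 (3 mol%), P(o-tol)3 (6 mol%), Et3N, DMF, 110 °C
Reagents that add atoms: none (2 is a reactant, numbered)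
Why: Mizoroki–Heck coupling gives the E-stilbene selectively, through syn-insertion and then β-hydride elimination. The free phenol and aldehyde are tolerated.

**Step 2**
Reactants: 4 (2-bromo-4,6-dimethoxybenzaldehyde)
Product: 5, 2-bromo-6-hydroxy-4-methoxybenzaldehyde
Conditions: BCl3 (1.2 equiv), CH2Cl2, −78 → 0 °C, 2 h
Reagents that add atoms: none
Why: BCl3 chelates the aldehyde C=O and cleaves only the adjacent (ortho) OMe, the usual regioselective demethylation of 2-methoxybenzaldehydes; the para-OMe and the Br survive.

**Step 3**
Reactants: 5; 6 (3,5-dimethoxyphenylmagnesium bromide)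
Product: 7, 3-bromo-2-[(3,5-dimethoxyphenyl)(hydroxy)methyl]-5-methoxyphenol (racemic carbinol)
Conditions: 6 (2.5 equiv), THF, 0 → 25 °C, 2 h; sat. NH4Cl work-up; product used crude
Reagents that add atoms: 6, 3,5-dimethoxyphenylmagnesium bromide, COc1cc(OC)cc([Mg]Br)c1 (adds the 3,5-dimethoxyphenyl carbinol unit)
Why: Grignard 1,2-addition to the aldehyde (the first equivalent deprotonates the phenol). The carbinol centre is destroyed later when the o-quinone methide forms, so its configuration is irrelevant.

**Step 4**
Reactants: 7; 3
Product: 8, 2-[(3,5-dimethoxyphenyl)(hydroxy)methyl]-3-{hydroxy[2-hydroxy-5-((E)-3,5-dimethoxystyryl)phenyl]methyl}-5-methoxyphenol (mixture of carbinol diastereomers)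
Conditions: 7, n-BuLi (2.1 equiv) then t-BuLi (2.1 equiv), THF, −78 °C, 20 min; then the lithium phenoxide of 3 (3 + LiHMDS, 1.5 equiv), −78 → 0 °C; NH4Cl work-up
Reagents that add atoms: none (3 is a reactant, numbered)
Why: n-BuLi deprotonates both OH groups, and t-BuLi then effects Li/Br exchange. The resulting aryllithium adds 1,2 to the aldehyde of 3 (organolithium addition). Both new carbinol centres are removed in the next steps.

**Step 5**
Reactants: 8; 9 (sodium p-toluenesulfinate)
Product: 10, the bis(α-tosyl) bisphenol (both carbinol OH replaced by p-tolylsulfonyl)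
Conditions: 9 (5 equiv), HCO2H, CH2Cl2, 25 °C, 3 h; crude used
Reagents that add atoms: 9, sodium p-toluenesulfinate, Cc1ccc(cc1)S(=O)[O-].[Na+] (adds 2 p-TolSO2)
Why: The electron-rich o-hydroxybenzhydrols ionise under acid to o-quinone methides or benzhydryl cations, which sulfinate traps at sulfur (the standard route to o-QM precursors). Ionisation is reversible, so any 1,3-dihydroisobenzofuran ether formed between the two neighbouring carbinols is re-opened and funnels to the bis-sulfone. Both stereo-labile carbinols become masked o-QM precursors.

**Step 6 (new step)**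
Reactants: 10; 11 (4-methoxybenzyl bromide); 12 (catalyst)
Product: 13, heptamethyl ether of diptoindonesin B, with all four stereocentres set
Conditions: 11 (3.0 equiv), 12 (30 mol%), Cs2CO3 (6 equiv), MeCN (0.02 M), 0 → 25 °C, 48 h
Reagents that add atoms: 11, 4-methoxybenzyl bromide, COc1ccc(CBr)cc1 (adds two 4-MeOC6H4CH units, which become C2 and C2′); catalyst 12 leaves no atoms
Why: Proposed new method: chiral-sulfide-catalysed, one-pot double o-QM/sulfonium-ylide [4+1] annulation that forms both dihydrobenzofuran rings and four stereocentres. Cs2CO3 eliminates sulfinate from each phenoxide sulfone to give two o-QMs. Bromide 11 and sulfide 12 form the S-(4-methoxybenzyl) thiolanium salt, and base converts it to the ylide. The ylide adds 1,4 to each o-QM to give an anti betaine, and the phenoxide then displaces the sulfide (intramolecular SN2), releasing 12 and fixing the trans-2,3-diaryl geometry. The C2-symmetric thiolane sets the face selectivity of the ylide addition at each o-QM, giving (2S,3S) and (2′S,3′S). The closest known reactions are the racemic trans-selective [4+1] of o-QMs with sulfonium ylides and the sulfide-catalysed asymmetric ylide epoxidations that use benzyl bromides. The new elements are the asymmetric catalytic version on diaryl o-QMs, the double annulation, and the fully oxygenated polyaryl substrate.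

**Step 7**
Reactants: 13
Product: 14, trans-diptoindonesin B (target)
Conditions: BBr3 (15 equiv), CH2Cl2, −78 → 0 °C, 3 h; MeOH quench; reverse-phase HPLC; protected from light
Reagents that add atoms: none
Why: BBr3 cleaves all seven aryl methyl ethers. The stereocentres are not touched, and the E-olefin and trans-dihydrobenzofurans survive at ≤ 0 °C, as in permethyl-viniferin deprotections.

**Structure checks:**
- Ring B carries C3 at B1 (from the Br), C3′ at B6 (from the CHO), the ring O at B5 (from the demethylated OMe) and OMe→OH at B3, which matches the target.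
- The styryl group sits para to the ring-A oxygen, as in the target.
- The SMILES of 14 gives S at C2, C3, C2′ and C3′. Each ring has its two aryl groups on opposite faces, so both rings are trans.
- All four stereocentres are formed in Step 6 and none is touched afterwards.
- The 7 OMe of 13 give the 7 OH of 14.
- Carbon count: 10 has 47 C; removing two p-Tol (2 × 7 = 14 C) and adding two 4-MeOC6H4CH units (2 × 8 = 16 C) gives 49 C for 13, which is the 42 C of 14 plus 7 OMe.

## Compound list
1 | 5-bromo-2-hydroxybenzaldehyde | O=Cc1cc(Br)ccc1O | starting material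
2 | 3,5-dimethoxystyrene | C=Cc1cc(OC)cc(OC)c1 | starting material
3 | 5-[(E)-2-(3,5-dimethoxyphenyl)ethenyl]-2-hydroxybenzaldehyde | O=Cc1cc(/C=C/c2cc(OC)cc(OC)c2)ccc1O | intermediate
4 | 2-bromo-4,6-dimethoxybenzaldehyde | COc1cc(Br)c(C=O)c(OC)c1 | starting material
5 | 2-bromo-6-hydroxy-4-methoxybenzaldehyde | COc1cc(O)c(C=O)c(Br)c1 | intermediate
6 | 3,5-dimethoxyphenylmagnesium bromide | COc1cc(OC)cc([Mg]Br)c1 | starting material (reagent)
7 | 3-bromo-2-[(3,5-dimethoxyphenyl)(hydroxy)methyl]-5-methoxyphenol (racemic) | COc1cc(O)c(C(O)c2cc(OC)cc(OC)c2)c(Br)c1 | intermediate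
8 | bis-benzhydrol (Step 4 product; carbinol diastereomers) | COc1cc(O)c(C(O)c2cc(OC)cc(OC)c2)c(C(O)c2cc(/C=C/c3cc(OC)cc(OC)c3)ccc2O)c1 | intermediate
9 | sodium p-toluenesulfinate | Cc1ccc(cc1)S(=O)[O-].[Na+] | starting material (reagent)
10 | bis(α-tosyl) bisphenol | COc1cc(O)c(C(c2cc(OC)cc(OC)c2)S(=O)(=O)c2ccc(C)cc2)c(C(c2cc(/C=C/c3cc(OC)cc(OC)c3)ccc2O)S(=O)(=O)c2ccc(C)cc2)c1 | intermediate
11 | 4-methoxybenzyl bromide | COc1ccc(CBr)cc1 | starting material
12 | (2S,5S)-2,5-dimethylthiolane (chiral sulfide catalyst) | C[C@H]1CC[C@H](C)S1 | starting material (catalyst)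
13 | heptamethyl ether of diptoindonesin B, (2S,3S)/(2′S,3′S) all-trans | COc1ccc([C@H]2Oc3ccc(/C=C/c4cc(OC)cc(OC)c4)cc3[C@@H]2c2cc(OC)cc3c2[C@H](c2cc(OC)cc(OC)c2)[C@@H](c2ccc(OC)cc2)O3)cc1 | intermediate
14 | trans-diptoindonesin B | Oc1ccc([C@H]2Oc3ccc(/C=C/c4cc(O)cc(O)c4)cc3[C@@H]2c2cc(O)cc3c2[C@H](c2cc(O)cc(O)c2)[C@@H](c2ccc(O)cc2)O3)cc1 | target

## Totals
Total steps: 7. Longest linear sequence: 6 (4 → 5 → 7 → 8 → 10 → 13 → 14; the Heck step feeds Step 4).

## Three steps most likely to fail
1. **Step 6 (proposed new step).** Enantio- or diastereocontrol may be poor, or the two adjacent o-QMs may oligomerise because of steric congestion.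
   Fallback (known chemistry): run the known racemic trans-selective [4+1] with an achiral dimethylsulfonium benzylide (Me2S, 11, Cs2CO3). Then isolate the all-S enantiomer of 13 from the stereoisomeric mixture by preparative chiral-stationary-phase HPLC. This is resolution in place of asymmetric catalysis.
2. **Step 4.** The hindered polyanionic Li/Br exchange and the addition to a deactivated phenoxide-aldehyde may give low yields.
   Fallback: avoid the organolithium. Convert the aryl bromide of 7 to the pinacol boronate (B2pin2, Pd(dppf)Cl2, KOAc), then add it to aldehyde 3 by Rh(I)-catalysed 1,2-arylation, so the coupling is catalytic boron chemistry.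
3. **Step 7.** BBr3 may open the benzylic C–O bond of the dihydrobenzofurans or epimerise them.
   Fallback: rebuild the skeleton with benzyl ethers in place of methyl ethers. Use 4-benzyloxybenzyl bromide in Step 6, 3,5-bis(benzyloxy)phenylMgBr in Step 3, 3,5-bis(benzyloxy)styrene in Step 1 and 2-bromo-4,6-bis(benzyloxy)benzaldehyde in Step 2. Then remove all benzyl groups with BCl3/pentamethylbenzene at −78 °C, which avoids strongly ionising BBr3 conditions.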